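**Retrosynthetic overview**
1. The target comes from a tri-O-benzyl β-hydroxy ketone by one global hydrogenolysis.
2. Key disconnection, catechol aryl–C1 bond: the ketone β-carbon C1 is used as a nucleophile (a ketone homoenolate released from a 1-substituted cyclopropanol by palladium) and is joined to the electrophilic carbon of 4-bromo-1,2-bis(benzyloxy)benzene.
3. The cyclopropanol comes from a Kulinkovich reaction on an (R)-β-hydroxy ester; C1 and C2 of the heptane chain come from EtMgBr.
4. The (R)-β-hydroxy ester comes from Noyori hydrogenation (sets the only stereocenter) of a β-keto ester made by γ-alkylation of the ethyl acetoacetate dianion with O-benzylvanillyl chloride.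
5. Rings: both arenes are bought; the only ring made is the sacrificial cyclopropanol (formed in step 3, opened in step 4).

Assumption: 4-(benzyloxy)-3-methoxybenzyl chloride and 4-bromo-1,2-bis(benzyloxy)benzene are bought as catalogue compounds.
Assumption: catalyst-bound transient species (titanacyclopropane, organopalladium intermediates) and salts that are only protonated on work-up get no compound number.

The target stereocenter is (5R) by CIP analysis of the given SMILES (OH > CH2C(=O) > CH2CH2Ar > H).

**Route**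

Step 1
Reactants: 1 ethyl acetoacetate; 2 4-(benzyloxy)-3-methoxybenzyl chloride
Product: 4 ethyl 5-[4-(benzyloxy)-3-methoxyphenyl]-3-oxopentanoate, via ethyl acetoacetate dianion 3 (not isolated)
Conditions: NaH (1.1 equiv), THF, 0 °C; n-BuLi (1.05 equiv), 0 °C; then 2 (0.9 equiv), 0 °C to rt; aq. HCl
Reagents that add atoms: none
Why: Weiler dianion γ-alkylation, in which the more basic terminal carbanion of the dianion displaces the benzylic chloride by SN2 while the stabilised α-enolate stays untouched.

Step 2
Reactants: 4 ethyl 5-[4-(benzyloxy)-3-methoxyphenyl]-3-oxopentanoate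
Product: 5 ethyl (3R)-5-[4-(benzyloxy)-3-methoxyphenyl]-3-hydroxypentanoate
Conditions: H2 (50 bar), [RuCl(p-cymene)((R)-BINAP)]Cl (0.5 mol%), EtOH, 50 °C
Reagents that add atoms: none
Why: Noyori asymmetric hydrogenation, in which the β-keto ester chelates divalent ruthenium and the (R)-BINAP ligand directs hydride to one carbonyl face to give the (R)-alcohol (typically ≥97% ee, as for (R)-3-hydroxybutanoate), the aryl benzyl ether being inert to this homogeneous catalyst.

Step 3
Reactants: 5 ethyl (3R)-5-[4-(benzyloxy)-3-methoxyphenyl]-3-hydroxypentanoate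
Product: 7 1-[(2R)-4-[4-(benzyloxy)-3-methoxyphenyl]-2-hydroxybutyl]cyclopropan-1-ol, via bromomagnesium alkoxide of the hydroxy ester 6 (not isolated)
Conditions: Ti(OiPr)4 (0.3 equiv), EtMgBr (4 equiv, added over 3 h), THF/Et2O, 0 °C to rt; then H2O
Reagents that add atoms: ethylmagnesium bromide, CC[Mg]Br
Why: Kulinkovich cyclopropanation, in which the titanacyclopropane formed from EtMgBr and Ti(OiPr)4 adds twice to the ester carbonyl as a 1,2-dicarbanion while the first equivalent of Grignard reagent masks the free hydroxyl as its magnesium alkoxide, and the stereocenter, which carries no acidic hydrogen, is untouched.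

Step 4
Reactants: 7 1-[(2R)-4-[4-(benzyloxy)-3-methoxyphenyl]-2-hydroxybutyl]cyclopropan-1-ol; 8 4-bromo-1,2-bis(benzyloxy)benzene (1.2 equiv)
Product: 9 (5R)-1-[3,4-bis(benzyloxy)phenyl]-7-[4-(benzyloxy)-3-methoxyphenyl]-5-hydroxyheptan-3-one
Conditions: Pd(OAc)2 (5 mol%), XPhos (10 mol%), Cs2CO3 (2 equiv), toluene, 80 °C, under argon
Reagents that add atoms: none
Why: Palladium-catalysed ring-opening cross-coupling of a cyclopropanol (ketone homoenolate arylation), in which 8 adds oxidatively to zerovalent palladium, the cyclopropoxide (no β-hydrogen) replaces bromide and opens by strain-driven β-carbon elimination to a palladium homoenolate that undergoes C–C reductive elimination, favoured by the bulky XPhos ligand over β-hydride elimination; the remote carbinol stereocenter is not involved.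

Step 5
Reactants: 9 (5R)-1-[3,4-bis(benzyloxy)phenyl]-7-[4-(benzyloxy)-3-methoxyphenyl]-5-hydroxyheptan-3-one
Product: 10 (5R)-1-(3,4-dihydroxyphenyl)-5-hydroxy-7-(4-hydroxy-3-methoxyphenyl)heptan-3-one (CNP0094522.1)
Conditions: H2 (1 atm), Pd/C (10 wt% palladium metal on carbon), EtOAc/MeOH, rt; concentrate under argon
Reagents that add atoms: none
Why: Catalytic hydrogenolysis cleaves the three aryl benzyl ethers, while the aliphatic ketone, the non-benzylic secondary alcohol and the stereocenter are inert under these neutral conditions.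

**Compound list**
1 | ethyl acetoacetate | CCOC(=O)CC(C)=O | starting material
2 | 4-(benzyloxy)-3-methoxybenzyl chloride | COc1cc(CCl)ccc1OCc1ccccc1 | starting material
3 | sodium lithium dienolate (dianion) of ethyl acetoacetate | [Na+].[Li+].C=C([O-])C=C([O-])OCC | intermediate
4 | ethyl 5-[4-(benzyloxy)-3-methoxyphenyl]-3-oxopentanoate | COc1cc(CCC(=O)CC(=O)OCC)ccc1OCc1ccccc1 | intermediate
5 | ethyl (3R)-5-[4-(benzyloxy)-3-methoxyphenyl]-3-hydroxypentanoate | COc1cc(CC[C@@H](O)CC(=O)OCC)ccc1OCc1ccccc1 | intermediate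
6 | ethyl (3R)-5-[4-(benzyloxy)-3-methoxyphenyl]-3-[(bromomagnesio)oxy]pentanoate | COc1cc(CC[C@@H](O[Mg]Br)CC(=O)OCC)ccc1OCc1ccccc1 | intermediate
7 | 1-[(2R)-4-[4-(benzyloxy)-3-methoxyphenyl]-2-hydroxybutyl]cyclopropan-1-ol | COc1cc(CC[C@@H](O)CC2(O)CC2)ccc1OCc1ccccc1 | intermediate
8 | 4-bromo-1,2-bis(benzyloxy)benzene | Brc1ccc(OCc2ccccc2)c(OCc2ccccc2)c1 | starting material
9 | (5R)-1-[3,4-bis(benzyloxy)phenyl]-7-[4-(benzyloxy)-3-methoxyphenyl]-5-hydroxyheptan-3-one | COc1cc(CC[C@@H](O)CC(=O)CCc2ccc(OCc3ccccc3)c(OCc3ccccc3)c2)ccc1OCc1ccccc1 | intermediate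
10 | (5R)-1-(3,4-dihydroxyphenyl)-5-hydroxy-7-(4-hydroxy-3-methoxyphenyl)heptan-3-one | COc1cc(CC[C@@H](O)CC(=O)CCc2ccc(O)c(O)c2)ccc1O | target

**Step count and risks**
Total steps: 5. Longest linear sequence: 5 steps (1 and 2 to 10); aryl bromide 8 enters convergently in step 4.

Step 4 is the most likely to fail. The palladium homoenolate may lose a β-hydride to give the vinyl ketone, the arylpalladium bromide may oxidise the free secondary alcohol, and the β-hydroxy ketone may dehydrate on hot carbonate. The fallback replaces the homoenolate coupling by a conjugate addition and sets out from 5. Aminolysis with Me(MeO)NH·HCl and i-PrMgCl (THF, −20 °C) gives the Weinreb amide (3R)-5-[4-(benzyloxy)-3-methoxyphenyl]-3-hydroxy-N-methoxy-N-methylpentanamide F1. CH2=CHMgBr (THF, 0 °C, inverse quench into cold aq. KHSO4) gives the vinyl ketone (5R)-7-[4-(benzyloxy)-3-methoxyphenyl]-5-hydroxyhept-1-en-3-one F2. Rhodium-catalysed 1,4-addition of 3,4-bis(benzyloxy)phenylboronic acid ([Rh(cod)Cl]2, KOH, dioxane/H2O, 40 °C) comes back to the route at 9.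

Step 3 is the second risk. The stoichiometric β-alkoxide of 6 may tie up the titanium catalyst and stall the Kulinkovich reaction. The fallback masks the alcohol with a group that the last step removes anyway and sets out from 5. Benzyl 2,2,2-trichloroacetimidate with catalytic TfOH (CH2Cl2/cyclohexane, 0 °C) gives the benzyl ether ethyl (3R)-3-(benzyloxy)-5-[4-(benzyloxy)-3-methoxyphenyl]pentanoate F3. The Kulinkovich reaction under the step 3 conditions (2.5 equiv EtMgBr) gives the cyclopropanol 1-[(2R)-2-(benzyloxy)-4-[4-(benzyloxy)-3-methoxyphenyl]butyl]cyclopropan-1-ol F4. Coupling with 8 under the step 4 conditions gives the tetrabenzyl ketone (5R)-5-(benzyloxy)-1-[3,4-bis(benzyloxy)phenyl]-7-[4-(benzyloxy)-3-methoxyphenyl]heptan-3-one F5, which no longer carries a free alcohol. The hydrogenolysis of step 5 then removes all four benzyl groups and comes back to the route at 10.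

Step 1 is the third risk. The electron-rich benzylic chloride may give dialkylation, O-alkylation or homocoupling with the strongly basic dianion. The fallback builds the β-keto ester from a nitrile and sets out from 2. LiCH2CN (from excess MeCN and LiN(iPr)2, THF, −78 °C) gives the nitrile 3-[4-(benzyloxy)-3-methoxyphenyl]propanenitrile F6. A Blaise reaction with BrCH2CO2Et and activated Zn dust (THF, reflux), then aq. HCl hydrolysis of the zinc enaminate, comes back to the route at 4.

**Further compounds**
F1 | step 4 | (3R)-5-[4-(benzyloxy)-3-methoxyphenyl]-3-hydroxy-N-methoxy-N-methylpentanamide | COc1cc(CC[C@@H](O)CC(=O)N(C)OC)ccc1OCc1ccccc1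
F2 | step 4 | (5R)-7-[4-(benzyloxy)-3-methoxyphenyl]-5-hydroxyhept-1-en-3-one | COc1cc(CC[C@@H](O)CC(=O)C=C)ccc1OCc1ccccc1
F3 | step 3 | ethyl (3R)-3-(benzyloxy)-5-[4-(benzyloxy)-3-methoxyphenyl]pentanoate | COc1cc(CC[C@@H](OCc2ccccc2)CC(=O)OCC)ccc1OCc1ccccc1
F4 | step 3 | 1-[(2R)-2-(benzyloxy)-4-[4-(benzyloxy)-3-methoxyphenyl]butyl]cyclopropan-1-ol | COc1cc(CC[C@@H](OCc2ccccc2)CC2(O)CC2)ccc1OCc1ccccc1
F5 | step 3 | (5R)-5-(benzyloxy)-1-[3,4-bis(benzyloxy)phenyl]-7-[4-(benzyloxy)-3-methoxyphenyl]heptan-3-one | COc1cc(CC[C@@H](OCc2ccccc2)CC(=O)CCc2ccc(OCc3ccccc3)c(OCc3ccccc3)c2)ccc1OCc1ccccc1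
F6 | step 1 | 3-[4-(benzyloxy)-3-methoxyphenyl]propanenitrile | COc1cc(CCC#N)ccc1OCc1ccccc1
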